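At the first moment of south, with [G] as charged, the rate per Q, the constant of the first step times [G], is 0.616 min⁻¹, a value that falls as G is used up with Q, and J and X relax towards each other at 0.0206 min⁻¹, so at the start J is made much faster than it relaxes. Control then passes from the coupling to the clock. I have to choose the set-up for the next run.

in all of them: Z 20.0 mM

|  | Q | G | time | remark |
|---|---|---|---|---|
| south | 20 mM | 22.0 mM | 40 min | a closed flask charged with all of it at once and left for 40 min |
| south-east | 20 mM | 22.0 mM |  | one stirred flow tank at steady state, fed with the mixture as stated, mean residence time 40 min |
| north-west | 20 mM | 22.0 mM (fed, over 32.0 min) | 40 min | all but G at the start; G goes in evenly over 32.0 min, the run ends at 40 min |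
| south-west | 20 mM (fed, over 32.0 min) | 22.0 mM | 40 min | a stirred flask in which Q is dosed at a steady rate over 32.0 min without added volume, worked up at 40 min |

    Q + G → J + D (k1 = 28 M⁻¹ min⁻¹)
    J ⇌ X (K2 = 2.7, k2 = 0.015 min⁻¹)
    G + Z → G.Z (k3 = 0.56 M⁻¹ min⁻¹)

- the stated concentrations are those of everything mixed, before any reaction; amounts are the same in each set-up
- the feed brings no volume worth counting
- run time (south): 40 min

1. the set-up with the highest amount of J at the outlet or at the end, in percent of the Q put in ("none" if the first two lie within 2 percentage points) (south / south-east / north-west / south-west / none)
2. amount of J at the outlet or at the end, in percent of the Q put in, south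
3. amount of J at the outlet or at the end, in percent of the Q put in, south-east
4. amount of J at the outlet or at the end, in percent of the Q put in, north-west
5. amount of J at the outlet or at the end, in percent of the Q put in, south-west

I reckon with the keep: the share of J formed at some moment that is still J a given age later. It is the equilibrium share 27.0% plus the remaining share times exp(−λ·age), with λ the relaxation rate above. In south the age is about the run time. In the tank I average the decay over the residence times, which gives a bound, since I take every Q as reacted. Under dosing, turnover follows the feed, so the mean age is 24.0 min, and the keep at that age is 71.6%.

In north-west, G enters a flask rich in Q, which at the start takes it 50.0 times faster than Z does, so I count no loss there. In south-west, G waits beside Z, and with [G] falling evenly I estimate a loss of 3.61 mM. That is more than the excess of 2.00 mM, so G becomes the limiting reagent and the keep applies to a smaller share of Q: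

south: 59.1%
south-east, upper bound: 67.1%
north-west: the keep itself
south-west: 65.8%

I would run north-west, dosing G.

The forecast names north-west, gives 60.5%, 54.8%, 68.3% and 62.7% for south, south-east, north-west and south-west, and says of north-west: “G stays low, so little is lost to Z”.

The simulation gives 60.4%, 54.8%, 68.3% and 62.7% in that order, and north-west comes out best.

The main reason south-east falls short of full yield is the step from J to X: with that step struck out, both ways, south-east holds 81.8% of J against 54.8%. North-west still has 7.5% of its Q at 40.0 min, and the keep on the reacted remainder gives 66.2%. A neighbour of south-west with 5.0 mM of Z forms less G.Z than south-west and leaves 8.2% of its Q. The keep on its remainder gives 65.7%, and that flask holds 68.2% of J.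

All constants were set for the occasion; no experiment stands behind them.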